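Remark on the chemistry: atoms carry germacrane numbers (ring C1–C10, lactone carbons C11–C13, C14 on C10, C15 on C4); β is the face of C14 and of the C7 side chain; (S)-(+)-carvone of high enantiomeric purity is assumed as the only source of absolute configuration.

## The problem

The target 25 is 1β,2α-epoxy-10α-hydroxy-8β-isobutyryloxy-3-oxogermacra-4Z,11(13)-dien-12,6α-olide. It is a ten-membered carbocycle carrying a trans-fused α-methylene-γ-butyrolactone across C6–C7. The ring holds a cross-conjugated C3 ketone between a Z-trisubstituted C4=C5 alkene and a trans epoxide at C1–C2. The E alkene from which that epoxide derives lies next to the quaternary C10 carbinol; its Z isomer would collapse to a 3,10-hemiketal, so neither a medium-ring closure nor an equilibration can be trusted to deliver the right geometry. There are six stereocentres: the contiguous triad C6/C7/C8, the quaternary carbinol C10, and C1/C2. In an open chain nothing links C7 to C10, whereas in six-membered rings C7 can control C6, and C10 can control C8 (1,3) and the face of C1=C2. The α-methylene lactone (Michael acceptor), the epoxy ketone beside a tertiary alcohol (epoxide migration) and the isobutyrate must appear late. The feature that the plan exploits: C3 (ketone) and C8 (acyloxy carbon) stand 1,6 across the ring and both carry oxygen. A bond between them divides the ten-membered ring into two six-membered rings, and ring A (C3–C4(C15)=C5–C6–C7(C11–C13)–C8) is the 2-methyl-5-isopropenylcyclohex-2-enone of carvone.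

## Retrosynthesis

**25 ⇒ 22 (O6–C12).** The lactone C–O bond is cut last. Diol 22 (C6–OH, C12–OH) is closed by oxidative lactonization under neutral conditions, so the Michael acceptor never meets a base or nucleophile. The forward step must oxidize a primary allylic alcohol in preference to the secondary C6–OH.

**22 ⇒ 21 ⇒ 19 ⇒ 18 (epoxide C–O bonds, ester C–O).** The trans epoxide is traced to the E enone of 18 by nucleophilic epoxidation, which keeps the trans geometry and is delivered by the neighbouring C10 hydroxyl. This is done before the lactone exists, because hydroperoxide would also attack an α-methylene lactone. The isobutyrate goes onto the only secondary hydroxyl of 19.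

**18 ⇒ 17 (C8–H).** The C8 carbinol comes from the C8 ketone by internal hydride delivery from the C10 hydroxyl (1,3-anti). C10 is therefore the relay between the carvone-derived half and C8.

**17 ⇒ 15 (reconnect C3–C8; key).** Joining the two carbonyl carbons gives the cis-fused bicyclo[4.4.0]decene diol 15, which glycol cleavage reopens to the ten-membered ring. The neighbouring transannular bonds are worse: a C5–C10 bond (eudesmane type) would need the fusion carbon C10 to carry both methyl and oxygen, and a C1–C6 or C2–C7 bond would place the fusion on carbons that must end as CH. Only C3/C8 are both oxygenated, so the cleavage itself creates two wanted functional groups. The Z geometry of C4=C5 is automatic in a six-membered ring, and the E enone follows by loss of HBr from C1/C2.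

**15 ⇒ 14 ⇒ 13 (C10–O, C1–Br; C1=C10).** Ring B is a 1-methylcyclohexene. Anti hydroxybromination puts the hydroxyl on tertiary C10 and a leaving group on C1, with the face set by the cis-fused bicycle. The cyclohexene is closed by metathesis of an allyl group on C3 and a methallyl group on C8.

**13 ⇒ 10 + 11; 10 ⇒ 9 ⇒ 8 ⇒ 7 ⇒ 5 + 6 (C2–C3, C6–O, C8–C9).** Allylmagnesium bromide 11 adds to the C3 ketone of 10. The C6 oxygen is introduced by γ-oxidation of the dienol ether 8, which is regiochemically unambiguous only because C8 of 7 is already quaternary (no α′ proton left, no aromatization possible). C8 is quaternized by alkylating silyloxy ketone 5 with methallyl bromide 6.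

**5 ⇒ 3 ⇒ 2 ⇒ 1 (C8–O, C12–O).** α′-Hydroxylation and allylic oxidation of the isopropenyl methyl lead back to (S)-carvone 1. Carvone supplies C3–C8, C11–C13, C15, the C7 stereocentre and the Z alkene; 6 supplies C9, C10, C14; 11 supplies C1, C2; isobutyric anhydride 20 supplies the ester.

## Roads not taken

**Alternative 1:** the most obvious cut is C6–C7 together with O–C12. An intramolecular Nozaki–Hiyama–Kishi or Barbier allylation (CrCl2 or indium) of the seco aldehyde/allylic bromide A1 would close the ring and the lactone at once. The (Z)-2-(bromomethyl)alkenoate reacts through a Zimmerman–Traxler chair as a Z-crotyl-type reagent and gives the syn adduct, that is the 6,7-cis lactone A2 rather than the trans fusion. The C8 stereocentre next to the reacting carbon adds a second, uncontrolled bias. A1 also requires a Z-trisubstituted enal, an E alkene, C8 and C10 to be built one by one in an open chain. The carvone plan takes C7, the Z alkene and the trans C6/C7 relationship from a ring.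

**Alternative 2:** cut C1=C2 and close the ring by metathesis of the divinyl compound A3 (vinyl ketone plus vinyl carbinol) with a ruthenium carbene. Metathesis to ten-membered rings is reversible and strain-limited. Under thermodynamic control the alkene next to the quaternary carbinol would be expected to appear as the 1Z isomer A4, which cannot give the trans epoxide by direct epoxidation. Dimerization competes, and all stereocentres must again be built beforehand in a chain.

**Alternative 3:** cut C3–C4 and close by Nozaki–Hiyama–Kishi coupling (CrCl2, NiCl2 catalyst) of the Z-vinyl iodide/epoxy aldehyde A5, then oxidize carbinol A6. This is the safest way to fix the epoxide (Sharpless epoxidation of an open-chain E allylic alcohol) and both alkene geometries. It pays for that with a long linear sequence in which C6, C7, C8 and C10 each need a separate reagent-controlled step, and with a medium-ring closure onto a hindered aldehyde. The chosen plan never closes a ten-membered ring, and it relays stereochemistry from C7 through two six-membered rings.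

Key step: step 11

## Steps

Step 1
Reactants: 1 (S)-(+)-carvone
Product: 2 (5S)-5-(3-hydroxyprop-1-en-2-yl)-2-methylcyclohex-2-en-1-one
Conditions: SeO2 (0.3 equiv), t-BuOOH, CH2Cl2, 23 °C
Reagents that add atoms: tert-butyl hydroperoxide CC(C)(C)OO
Why: Allylic oxidation by SeO2 (ene reaction, then [2,3]-shift) with t-BuOOH as terminal oxidant; the 1,1-disubstituted isopropenyl group reacts at its methyl (future C12), the enone alkene is deactivated and C7 is not touched.

Step 2
Reactants: 2 allylic alcohol
Product: 3 tert-butyldimethylsilyl ether of 2
Conditions: t-BuMe2SiCl, imidazole, DMF, 23 °C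
Reagents that add atoms: tert-butyldimethylsilyl chloride CC(C)(C)[Si](C)(C)Cl
Why: Standard silylation of a primary alcohol; the ether survives the enolate, Grignard, metathesis and oxidation steps that follow.

Step 3
Reactants: 3 silyl ether
Product: 5 C8 trimethylsilyloxy ketone (C8 oxygen trans to the C7 side chain), via hydroxy ketone potassium alkoxide 4 (not isolated)
Conditions: KN(SiMe3)2, THF, -78 °C; 2-(phenylsulfonyl)-3-phenyloxaziridine; then Me3SiCl, -78 to 0 °C
Reagents that add atoms: 2-(phenylsulfonyl)-3-phenyloxaziridine O=S(=O)(N1OC1c1ccccc1)c1ccccc1; chlorotrimethylsilane C[Si](C)(C)Cl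
Why: Hydroxylation of the kinetic α′ enolate with an N-sulfonyloxaziridine, oxygen entering anti to the C7 side chain; the alkoxide is silylated in the same flask so that the next enolate can be formed at C8 and the oxygen cannot chelate later.

Step 4
Reactants: 5 silyloxy ketone; 6 3-bromo-2-methylprop-1-ene
Product: 7 C8-quaternary ketone (methallyl trans and OSiMe3 cis to the C7 side chain)
Conditions: LiN(iPr)2, THF/DMPU, -78 °C; then 6, -78 to -20 °C
Reagents that add atoms: none
Why: Alkylation of the tetrasubstituted α-silyloxy enolate, the electrophile again entering anti to the C7 side chain; the configuration of C8 steers steps 8 and 10 and its quaternary nature blocks α′ enolization.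

Step 5
Reactants: 7 quaternary ketone
Product: 8 trimethylsilyl dienol ether (C3-OSiMe3 with C3=C4 and C5=C6)
Conditions: Me3SiOTf, Et3N, CH2Cl2, 0 °C
Reagents that add atoms: trimethylsilyl trifluoromethanesulfonate C[Si](C)(C)OS(=O)(=O)C(F)(F)F
Why: Soft enolization; with C8 quaternary the only acidic position is the γ carbon C6, so the linear dienol ether forms.

Step 6
Reactants: 8 dienol ether
Product: 9 γ-hydroxy enone (6α-OH trans to the C7 side chain)
Conditions: dimethyldioxirane, acetone/CH2Cl2, -78 °C; aqueous NaHCO3 work-up
Reagents that add atoms: dimethyldioxirane CC1(C)OO1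
Why: Vinylogous Rubottom oxidation: the oxidant attacks the γ terminus (the α carbon C4 is fully substituted) from the face opposite the C7 side chain and the axial C8 silyloxy group, setting C6; the enol ether reacts far faster than the two 1,1-disubstituted alkenes.

Step 7
Reactants: 9 γ-hydroxy enone
Product: 10 C6 tert-butyldimethylsilyl ether
Conditions: t-BuMe2SiOTf, 2,6-lutidine, CH2Cl2, -78 °C
Reagents that add atoms: tert-butyldimethylsilyl trifluoromethanesulfonate CC(C)(C)[Si](C)(C)OS(=O)(=O)C(F)(F)F
Why: Silylation of the secondary allylic alcohol; it keeps C6-O from eliminating or undergoing retro-aldol cleavage once C8 becomes a ketone and distinguishes it from C8-OH at the acylation stage.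

Step 8
Reactants: 10 enone; 11 allylmagnesium bromide
Product: 13 cis-3,8-diol (allyl on C3 cis to methallyl on C8), via C8 trimethylsilyl ether 12 (not isolated)
Conditions: 11, THF, -78 °C; then MeOH, K2CO3 (cat.), 23 °C
Reagents that add atoms: none
Why: 1,2-Addition of the allyl Grignard reagent to the enone from the α face, anti to the pseudoaxial, non-chelating C8 silyloxy group, which places the two hydroxyls cis and the two alkenyl chains cis; methanolysis then removes the labile tertiary trimethylsilyl ether only.

Step 9
Reactants: 13 diene diol
Product: 14 cis-fused bicyclic diol (ring B with C1=C10)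
Conditions: second-generation Grubbs catalyst RuCl2(=CHPh)(H2IMes)(PCy3) (5 mol %), CH2Cl2, 40 °C
Reagents that add atoms: none
Why: Ring-closing metathesis of a monosubstituted and a 1,1-disubstituted alkene to a trisubstituted cyclohexene; the C11=C13 alkene is trans to the allyl group and could only give a tetrasubstituted alkene with the methallyl group, so it stays out.

Step 10
Reactants: 14 bicyclic diol
Product: 15 bromohydrin (10α-OH with C14 β and 1β-Br)
Conditions: N-bromosuccinimide, THF/H2O, 0 °C
Reagents that add atoms: N-bromosuccinimide O=C1CCC(=O)N1Br; water O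
Why: Hydroxybromination: Br+ adds to the convex β face of ring B (the α face is screened by the axial C8-C7 bond) and water opens the bromonium ion at tertiary C10 from the α face, which is both the Markovnikov and the trans-diaxial mode, so the C10 carbinol is set and C1 receives a leaving group; C4=C5 is deactivated by two allylic C-O bonds and C11=C13 is only 1,1-disubstituted.

Step 11
Reactants: 15 bromohydrin diol
Product: 17 ten-membered (1E,4Z)-dienedione, via bromo diketone 16 (not isolated)
Conditions: Pb(OAc)4, CH2Cl2, -20 °C; then Et3N, -20 to 0 °C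
Reagents that add atoms: none
Why: Criegee glycol cleavage: the cis tertiary hydroxyls at C3 and C8 displace two acetates of Pb(OAc)4, and the five-membered plumbate collapses with two-electron fragmentation of the C3-C8 bond, as in the known opening of cis-decalin-9,10-diols to cyclodecane-1,6-diones. No ring is closed; the ten-membered ring appears when the bond shared by the two six-membered rings breaks, so no medium-ring closure has to be paid for. The same event creates both carbonyl groups: C3, already conjugated to the C4=C5 bond whose Z geometry was fixed in carvone, and C8 at the oxidation level needed for step 12. The step needs one diol to be cleaved and 15 has only one (C10-OH has no hydroxylated neighbour), while the cis relationship from step 8 allows the cyclic plumbate. No stereocentre is created, and C6, C7 and C10 are untouched under the neutral conditions. Triethylamine then removes HBr from the β-bromo ketone 16 (E1cB) to give the C1=C2 enone; the E isomer is expected because the transition state leading to the Z isomer forces quaternary C10 with its three substituents cis to the C3 carbonyl (1,3-allylic strain), which the Z enone could relieve only by hemiketal formation. The base is kept cold and brief because H7 is now α to a ketone and allylic.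

Step 12
Reactants: 17 dienedione
Product: 18 8β-alcohol
Conditions: Me4NBH(OAc)3, MeCN/AcOH, -30 °C
Reagents that add atoms: none
Why: Evans–Saksena reduction: the C10 hydroxyl exchanges an acetate on boron and delivers hydride through a six-membered chair to the C8 ketone it is β to, giving the 1,3-anti diol (8β-OH); the cross-conjugated C3 ketone has no hydroxyl within reach across the E alkene and is not reduced.

Step 13
Reactants: 18 dienone diol
Product: 19 1β,2α-epoxide
Conditions: t-BuOOLi (from t-BuOOH and n-BuLi), THF, -20 °C
Reagents that add atoms: tert-butyl hydroperoxide CC(C)(C)OO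
Why: Nucleophilic (Weitz–Scheffer) epoxidation: the stepwise mechanism keeps the trans geometry of the E enone, and the unsubstituted C1=C2 is attacked in preference to the α-methylated C4=C5 and the unactivated C11=C13; the lithium alkoxide at C10 delivers the peroxide to C1 on the outer face of the ring, anti to C9, which corresponds to the 1β,2α-epoxide.

Step 14
Reactants: 19 epoxy diol; 20 isobutyric anhydride
Product: 21 8-O-isobutyrate
Conditions: 20, DMAP (cat.), Et3N, CH2Cl2, 0 °C
Reagents that add atoms: none
Why: DMAP-catalysed acylation of the only secondary hydroxyl; the tertiary C10-OH does not react and the mild base does not trigger epoxide migration.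

Step 15
Reactants: 21 bis-silyl ether
Product: 22 6,12-diol
Conditions: HF·pyridine, pyridine, THF, 0 to 23 °C
Reagents that add atoms: none
Why: Buffered fluoride-mediated cleavage of both silyl ethers; the electron-poor epoxy ketone and the ester tolerate buffered HF·pyridine.

Step 16
Reactants: 22 diol
Product: 25 target lactone, via enal 23 (not isolated), via lactol 24 (not isolated)
Conditions: TEMPO (cat.), PhI(OAc)2, CH2Cl2, 23 °C
Reagents that add atoms: none
Why: Oxidative lactonization: the oxoammonium salt oxidizes the primary allylic C12 alcohol faster than the secondary C6-OH, the C6 hydroxyl adds to the enal and the lactol is oxidized to the γ-lactone; the trans fusion follows from C6 and C7, and the α-methylene lactone is formed last under neutral conditions.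

## Compound list

1 | (S)-(+)-carvone, (5S)-2-methyl-5-(prop-1-en-2-yl)cyclohex-2-en-1-one | O=C1C(C)=CC[C@H](C(C)=C)C1 | starting material
2 | (5S)-5-(3-hydroxyprop-1-en-2-yl)-2-methylcyclohex-2-en-1-one (C12 hydroxylated carvone) | O=C1C(C)=CC[C@H](C(CO)=C)C1 | intermediate
3 | tert-butyldimethylsilyl ether of 2 | O=C1C(C)=CC[C@H](C(CO[Si](C)(C)C(C)(C)C)=C)C1 | intermediate
4 | potassium alkoxide of the C8 hydroxy ketone (C8-O trans to the C7 side chain) | O=C1C(C)=CC[C@H](C(CO[Si](C)(C)C(C)(C)C)=C)[C@H]1[O-].[K+] | intermediate
5 | (5R,6R)-5-[3-(tert-butyldimethylsilyloxy)prop-1-en-2-yl]-2-methyl-6-(trimethylsilyloxy)cyclohex-2-en-1-one | O=C1C(C)=CC[C@H](C(CO[Si](C)(C)C(C)(C)C)=C)[C@H]1O[Si](C)(C)C | intermediate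
6 | 3-bromo-2-methylprop-1-ene (methallyl bromide) | CC(=C)CBr | starting material
7 | C8-quaternary ketone: 5 carrying a 2-methylallyl group on C8 trans to the C7 side chain, OSiMe3 cis to it | O=C1C(C)=CC[C@H](C(CO[Si](C)(C)C(C)(C)C)=C)[C@]1(CC(C)=C)O[Si](C)(C)C | intermediate
8 | trimethylsilyl dienol ether of 7 (C3-OSiMe3, C3=C4, C5=C6) | C[Si](C)(C)OC1=C(C)C=C[C@H](C(CO[Si](C)(C)C(C)(C)C)=C)[C@]1(CC(C)=C)O[Si](C)(C)C | intermediate
9 | γ-hydroxy enone: 7 with a 6α-hydroxyl trans to the C7 side chain | O=C1C(C)=C[C@@H](O)[C@H](C(CO[Si](C)(C)C(C)(C)C)=C)[C@]1(CC(C)=C)O[Si](C)(C)C | intermediate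
10 | C6 tert-butyldimethylsilyl ether of 9 | O=C1C(C)=C[C@@H](O[Si](C)(C)C(C)(C)C)[C@H](C(CO[Si](C)(C)C(C)(C)C)=C)[C@]1(CC(C)=C)O[Si](C)(C)C | intermediate
11 | allylmagnesium bromide | C=CC[Mg]Br | starting material
12 | C3 allyl carbinol with C8-OSiMe3 (C3-OH cis to C8-O, allyl cis to methallyl) | O[C@]1(CC=C)C(C)=C[C@@H](O[Si](C)(C)C(C)(C)C)[C@H](C(CO[Si](C)(C)C(C)(C)C)=C)[C@]1(CC(C)=C)O[Si](C)(C)C | intermediate
13 | cis-3,8-diol carrying allyl (C3) and methallyl (C8) groups | O[C@]1(CC=C)C(C)=C[C@@H](O[Si](C)(C)C(C)(C)C)[C@H](C(CO[Si](C)(C)C(C)(C)C)=C)[C@]1(CC(C)=C)O | intermediate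
14 | cis-fused bicyclo[4.4.0]deca-diene-3,8-diol (ring A C4=C5, ring B C1=C10; both fusion hydroxyls β) | O[C@@]12CC=C(C)C[C@]1(O)[C@@H](C(CO[Si](C)(C)C(C)(C)C)=C)[C@H](O[Si](C)(C)C(C)(C)C)C=C2C | intermediate
15 | bromohydrin of 14: 10α-hydroxy (C14 β), 1β-bromo | O[C@@]12C[C@@H](Br)[C@](C)(O)C[C@]1(O)[C@@H](C(CO[Si](C)(C)C(C)(C)C)=C)[C@H](O[Si](C)(C)C(C)(C)C)C=C2C | intermediate
16 | ten-membered 1β-bromo-10α-hydroxy-3,8-dione (4Z) | O=C1C[C@@H](Br)[C@](C)(O)CC(=O)[C@@H](C(CO[Si](C)(C)C(C)(C)C)=C)[C@H](O[Si](C)(C)C(C)(C)C)/C=C1/C | intermediate
17 | (1E,4Z)-10α-hydroxy-6α,12-bis(tert-butyldimethylsilyloxy)germacra-1,4,11(13)-triene-3,8-dione | O=C1/C=C/[C@](C)(O)CC(=O)[C@@H](C(CO[Si](C)(C)C(C)(C)C)=C)[C@H](O[Si](C)(C)C(C)(C)C)/C=C1/C | intermediate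
18 | 8β,10α-diol of 17 (C8 ketone reduced) | O=C1/C=C/[C@](C)(O)C[C@@H](O)[C@@H](C(CO[Si](C)(C)C(C)(C)C)=C)[C@H](O[Si](C)(C)C(C)(C)C)/C=C1/C | intermediate
19 | 1β,2α-epoxide of 18 | O=C1[C@@H]2O[C@H]2[C@](C)(O)C[C@@H](O)[C@@H](C(CO[Si](C)(C)C(C)(C)C)=C)[C@H](O[Si](C)(C)C(C)(C)C)/C=C1/C | intermediate
20 | isobutyric anhydride | CC(C)C(=O)OC(=O)C(C)C | starting material
21 | 8-O-isobutyrate of 19 | O=C1[C@@H]2O[C@H]2[C@](C)(O)C[C@@H](OC(=O)C(C)C)[C@@H](C(CO[Si](C)(C)C(C)(C)C)=C)[C@H](O[Si](C)(C)C(C)(C)C)/C=C1/C | intermediate
22 | 6α,12-diol (both silyl ethers removed) | O=C1[C@@H]2O[C@H]2[C@](C)(O)C[C@@H](OC(=O)C(C)C)[C@@H](C(CO)=C)[C@H](O)/C=C1/C | intermediate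
23 | C12 enal with free 6α-hydroxyl | O=C1[C@@H]2O[C@H]2[C@](C)(O)C[C@@H](OC(=O)C(C)C)[C@@H](C(C=O)=C)[C@H](O)/C=C1/C | intermediate
24 | 12,6-lactol (C12 epimers) | O=C1[C@@H]2O[C@H]2[C@](C)(O)C[C@@H](OC(=O)C(C)C)[C@H]2C(=C)C(O)O[C@@H]2/C=C1/C | intermediate
25 | CNP0273626.1, 1β,2α-epoxy-10α-hydroxy-8β-isobutyryloxy-3-oxogermacra-4Z,11(13)-dien-12,6α-olide | C=C1C(=O)O[C@@H]2/C=C(/C)C(=O)[C@@H]3O[C@H]3[C@](C)(O)C[C@@H](OC(=O)C(C)C)[C@@H]12 | target

## Step count and least certain steps

Total: 16 steps; the longest linear sequence is 16 steps from (S)-carvone (6, 11 and 20 are purchased reagents).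

**Step 11 (key step).** The glycol cleavage itself should be reliable. What may go wrong afterwards is the elimination: loss of HBr could proceed through the cisoid conformer inherited from ring B and give the 1Z enone, which is trapped at once by addition of the C10 hydroxyl to C3. In addition, enolization of the new C8 ketone towards C7 could epimerize C7 or pull the C11=C13 double bond into conjugation.

**Step 10.** Bromonium formation on the concave face, opening at C1 instead of C10, capture of the bromonium ion by the axial C3 hydroxyl (transannular bromoetherification) or attack on the other two alkenes would each spoil the C10 centre. Fallback, setting out from 14 and returning at 17: epoxidation with mCPBA/NaHCO3, directed by the axial homoallylic C3 hydroxyl to the convex face, gives the β-epoxide F1. Dilute HClO4 in THF/H2O opens it trans-diaxially at C10 from the α face (no hydroxyl can participate from that side) to give the 1β,10α-diol F2. Ac2O/pyridine acetylates only the secondary C1 hydroxyl to give acetate F3. The conditions of step 11 then cleave the single remaining free glycol, and the β-acetoxy ketone loses acetic acid to give 17.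

**Step 13.** The peroxide may be delivered to the other face of C1=C2 if the ring prefers the other rotamer of the enone; the epoxide may migrate towards C10 under base (the C10 alkoxide attacking C1); C4=C5 may compete. Fallback, setting out from 18 and returning at 19: catalyst-controlled instead of substrate-controlled epoxidation, with iminium activation of the enone by a 9-amino-9-deoxy-epi-cinchona alkaloid salt and aqueous H2O2 under nearly neutral conditions. The face is chosen by taking the quinine- or the quinidine-derived catalyst. No new compound is made (entry F0).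

**Step 12.** The chair for internal hydride delivery has to fit the ten-membered ring, and C10 carries two carbon substituents of similar size, so hydride may reach the other face of C8. Fallback, setting out from 17 and returning at 21: the 8α-alcohol F4 (from the same reagent if it errs, or on purpose with NaBH4 at -78 °C, which reduces the saturated ketone before the cross-conjugated one) is epoxidized as in step 13 to the epoxy alcohol F5. F5 is then esterified with isobutyric acid under Mitsunobu conditions (PPh3, diisopropyl azodicarboxylate), which installs the isobutyrate with inversion at C8.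

**Step 4.** Deprotonation may occur at C6 instead of the hindered, oxygen-bearing C8; O-alkylation or silyl migration may compete; facial selectivity may be poor. Fallback, setting out from 5 and returning at 7: the enolate is trapped on oxygen with 2-methylallyl chloroformate to give the enol carbonate F6. Decarboxylative allylation with Pd(PPh3)4 in THF then forms the C8–C9 bond from the π-allyl palladium/enolate ion pair under neutral conditions.

## Further compounds

F1 | step 10 | 1β,10β-epoxide of bicyclic diol 14 | O[C@@]12C[C@H]3O[C@@]3(C)C[C@]1(O)[C@@H](C(CO[Si](C)(C)C(C)(C)C)=C)[C@H](O[Si](C)(C)C(C)(C)C)C=C2C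
F2 | step 10 | bicyclic 1β,10α-diol (with the 3,8-diol) | O[C@@]12C[C@@H](O)[C@](C)(O)C[C@]1(O)[C@@H](C(CO[Si](C)(C)C(C)(C)C)=C)[C@H](O[Si](C)(C)C(C)(C)C)C=C2C
F3 | step 10 | C1 acetate of F2 | O[C@@]12C[C@@H](OC(C)=O)[C@](C)(O)C[C@]1(O)[C@@H](C(CO[Si](C)(C)C(C)(C)C)=C)[C@H](O[Si](C)(C)C(C)(C)C)C=C2C
F0 | step 13 | none | none
F4 | step 12 | 8α-alcohol (C8 epimer of 18) | O=C1/C=C/[C@](C)(O)C[C@H](O)[C@@H](C(CO[Si](C)(C)C(C)(C)C)=C)[C@H](O[Si](C)(C)C(C)(C)C)/C=C1/C
F5 | step 12 | 1β,2α-epoxide of F4 (C8 epimer of 19) | O=C1[C@@H]2O[C@H]2[C@](C)(O)C[C@H](O)[C@@H](C(CO[Si](C)(C)C(C)(C)C)=C)[C@H](O[Si](C)(C)C(C)(C)C)/C=C1/C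
F6 | step 4 | 2-methylallyl enol carbonate of 5 (C3-O-carbonate, C3=C8, C8-OSiMe3) | CC1=CC[C@H](C(CO[Si](C)(C)C(C)(C)C)=C)C(O[Si](C)(C)C)=C1OC(=O)OCC(C)=C
A1 | alternative 1 | seco (Z)-enal/allylic bromide for closure of C6–C7 (C3 as silyl ether, either epimer) | O=C/C=C(/C)C(O[Si](C)(C)C(C)(C)C)/C=C/[C@](C)(O[Si](CC)(CC)CC)C[C@@H](OC(=O)C(C)C)/C=C(\CBr)C(=O)OC
A2 | alternative 1 | 6,7-cis lactone (6-epi) expected from the allylation | C=C1C(=O)O[C@H]2/C=C(/C)C(O[Si](C)(C)C(C)(C)C)/C=C/[C@](C)(O[Si](CC)(CC)CC)C[C@@H](OC(=O)C(C)C)[C@@H]12
A3 | alternative 2 | seco divinyl compound for metathesis at C1=C2 | C=C[C@](C)(O)C[C@@H](OC(=O)C(C)C)[C@H]1C(=C)C(=O)O[C@@H]1/C=C(/C)C(=O)C=C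
A4 | alternative 2 | (1Z,4Z)-dienone expected from metathesis | C=C1C(=O)O[C@@H]2/C=C(/C)C(=O)/C=C\[C@](C)(O)C[C@@H](OC(=O)C(C)C)[C@@H]12
A5 | alternative 3 | seco (Z)-vinyl iodide/trans-epoxy aldehyde for closure of C3–C4 | O=C[C@@H]1O[C@H]1[C@](C)(O)C[C@@H](OC(=O)C(C)C)[C@H]2C(=C)C(=O)O[C@@H]2/C=C(/C)I
A6 | alternative 3 | C3 carbinol from the chromium-mediated closure (C3 epimers) | C=C1C(=O)O[C@@H]2/C=C(/C)C(O)[C@@H]3O[C@H]3[C@](C)(O)C[C@@H](OC(=O)C(C)C)[C@@H]12
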